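## The problem

The target 19 is a 2-arylbenzofuran with no stereocentre; ring A (the benzo ring) is substituted everywhere except C7, with OH at C4, a 3-hydroxy-3-methylbutyl chain at C5 and OMe at C6. Ring B (the furan) carries a formyl group at C3 and ring C (the pendant aryl) at C2. The difficulty is regiochemical: four phenolic oxygens must be told apart, O4 and O4' ending free and O6 and O2' ending as methyl ethers. The chain must be placed at C5, between O4 and O6, although C5 and C7 of the phloroglucinol-type ring are electronically alike. The tertiary alcohol ionises in acid and then closes onto a free O4 to give a 2,2-dimethylchroman, or loses water. The C3 aldehyde is reducible, and at the carbinol level C3–CH2OH is a vinylogous hemiacetal-type position that ionises easily. The biaryl bond C2–C1' is flanked by the C3 carbon and by O2'. Those two atoms are the enabling feature: at the carboxylic acid level they can be joined as an ester C3–C(=O)–O–C2', whose six-membered lactone (the central ring of a coumestan) holds C1' over C2. Reductive opening returns the carbon to C3 and leaves O2' as the only free phenol.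

## Retrosynthesis

Benzofuran numbering is used throughout, with primed numbers for ring C.

**19 from 18 (O4–Bn and O4'–Bn).** The two free phenols are unmasked last from bis-benzyl ether 18 by hydrogenolysis, which is neutral. Acid-labile groups would expose the tertiary alcohol next to a liberated O4–H to chroman formation, and silyl ethers would not survive the basic steps. The forward step must cleave two aryl benzyl ethers faster than it reduces a deactivated, vinylogous formate-like aldehyde.

**18 from lactone 15 via 17 and 16 (bridge opening).** Aldehyde 18 comes from alcohol 17 by oxidation, 17 from phenol 16 by O-methylation, and 16 from lactone 15 by hydride reduction. Full reduction and reoxidation is preferred over partial reduction because the aryl ester tends to collapse and over-reduce. In 16 the only acidic OH is O2'–H, so carbonate and a methyl halide cannot touch the primary or tertiary alcohol, nor the benzylated O4 and O4'. This differentiation is the reason for the lactone.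

**15 from 14 (C2–C1', the key cut).** Cutting the biaryl bond inside the lactone gives aryl ester 14, with bromine on C1' and hydrogen on C2. An intermolecular cut of the same bond would need a prefunctionalised C2 and a doubly ortho-substituted coupling. The tether makes the coupling intramolecular, lets only C2–H reach the metal, and stores O2' as the ester oxygen. The forward reaction must insert into C–Br and activate C2–H without cleaving the aryl ester.

**14 from acid 11 and phenol 13 (ester C–O).** The ester divides the molecule into two halves of similar size. Phenol 13 comes from 4-bromoresorcinol 12 by benzylation of the hydroxyl remote from bromine. The esterification must be mild and non-acidic, since 11 carries the free tertiary alcohol.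

**11 from 10, and 10 from iodide 7 and alkene 8 via borane 9 (C5–CH2).** Acid 11 is the saponified ester 10. The chain is attached as a complete C5 unit by sp2–sp3 cross-coupling of aryl iodide 7 with borane 9, made in the flask from 8. This cut is preferred over an alkyne coupling because no hydrogenation is needed, so the O4 benzyl ether survives. The tertiary alcohol also enters after the only strongly acidic step and can stay unprotected to the end.

**7 from 6 from 5 (C5–I, O4–Bn).** Iodide 7 is the benzyl ether of iodophenol 6, which comes from phenol 5. The free, ester-chelated O4–H of 5 is used to direct the halogen to its ortho position C5 before it is capped. After capping, C5 and C7 would be hard to distinguish.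

**5 from 2 and 3 via 4 (O1–C2 and C3–C3a), and 2 from 1.** The furan ring with its C3 carboxylate comes in one operation from salicylaldehyde 2 and diazo ester 3 through hemiacetal 4. Aldehyde 2 is chosen because its two ortho hydroxyls are equivalent: whichever closes the ring, the other becomes O4–H, so no protecting group is needed to decide which oxygen becomes O1. Aldehyde 2 is the 4-O-methyl ether of commercial 1, methylated at its most acidic hydroxyl.

## Roads not taken

**Alternative 1:** The cut is C2–C3 at the dihydrofuran level. Rh2(OAc)4 would decompose aryldiazoacetate A1, and the carbene carbon would insert into the ether-activated benzylic C–H five atoms away to give dihydrobenzofuran A2 as a racemic cis/trans mixture.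
- Merits: ring C arrives as a simple benzyl unit with O2' already methylated, so no late phenol differentiation is needed. The key step runs at room temperature, and 1,5-insertion next to oxygen is a reliable reaction class. In these respects it is better than the chosen plan.
- Weak points: A1 needs an acetate side chain (one more C–C bond than a formyl group) on the fully substituted ring A, and a diazo transfer onto a doubly ortho-substituted arylacetate. The carbenoid sits between a pivalate carbonyl and an ether oxygen, so carbonyl-ylide and oxonium-ylide pathways compete. Two stereocentres are made only to be erased by a later dehydrogenation of a very electron-rich system. The ester-to-aldehyde adjustment and three different protecting groups remain.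
- Comparison: the chosen plan keeps ring B aromatic from step 2, needs no oxidation of the heterocycle, and reaches its acid in one step from a salicylaldehyde.

**Alternative 2:** The cut is O1–C2, with the C3 carboxylate seen as a former lactone carbonyl. NaOMe in methanol would open the lactone of spiro-epoxide A3. The freed phenoxide would open the epoxide at the benzylic carbon (5-exo), and acid would dehydrate to benzofuran ester A4.
- Merits: no transition metal is needed. The regiochemistry of ring closure is unambiguous, since attack at the other epoxide carbon would give a four-membered ring. A4 already carries the O2' methyl ether, so its endgame is one step shorter than the chosen one.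
- Weak points: A3 requires ring A at the arylacetic acid level, which is harder to reach than a salicylaldehyde. It also requires epoxidation of an exocyclic, ester-conjugated double bond whose lactone is opened by alkaline peroxide. The epoxide carries a strongly donating aryl group and can rearrange through a benzylic cation. The acidic dehydration exposes the free tertiary alcohol to acid.
- Comparison: overall length is similar. The chosen plan has the cheaper entry to ring A and a key step that involves no acid-labile intermediate.

**Alternative 3:** Four bonds of ring A are cut. Photochemical Wolff rearrangement of furyl diazoketone A5 in the presence of methoxyalkyne A6, then heating, would run through [2+2] addition, four-electron ring opening and six-electron closure to phenol A7.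
- Merits: OH at C4, chain at C5, OMe at C6 and H at C7 are dictated by the mechanism. This is better than the chosen plan, whose step 3 relies on ortho-selective iodination. The route is highly convergent and the aldehyde is already at the right oxidation level.
- Weak points: A5 is a trisubstituted furan needing several steps, including diazoketone formation, and A6 is a sensitive ynol ether. The electrocyclisation must engage the furan and give up its aromaticity for a time, so ketene dimerisation competes. Unmasking the dioxolane needs aqueous acid beside a free O4–H and the tertiary oxygen, which are the conditions for chroman formation.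
- Comparison: the chosen plan has a short supply line from commodity arenes and a Claisen relay in reserve for the iodination regiochemistry.

Key step: step 9

Remark on the chemistry: hemiacetal 4 is taken as a mixture of racemic diastereomers, and borane 9 is drawn with a free hydroxyl, since any O–B bond formed with excess borane is hydrolysed by the aqueous base of the coupling.

## Route

Step 1
Reactants: 1 2,4,6-trihydroxybenzaldehyde
Product: 2 2,6-dihydroxy-4-methoxybenzaldehyde
Conditions: MeI (1.0 equiv), K2CO3 (1.0 equiv), acetone, 0 °C to rt
Reagents that add atoms: iodomethane, CI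
Why: Williamson methylation of the most acidic hydroxyl; O4 is para to the formyl group and is the only OH not hydrogen-bonded to the carbonyl, so one equivalent of base should ionise and alkylate it first, as is usual for 2,4,6-trihydroxyaryl carbonyl compounds.

Step 2
Reactants: 2 2,6-dihydroxy-4-methoxybenzaldehyde; 3 ethyl diazoacetate
Product: 5 ethyl 4-hydroxy-6-methoxybenzofuran-3-carboxylate, via cyclic hemiacetal 4 (not isolated)
Conditions: N2CHCO2Et (1.5 equiv), HBF4·OEt2 (10 mol%), CH2Cl2, rt; then conc. H2SO4, rt
Reagents that add atoms: none
Why: Acid-catalysed addition of the diazo ester to the aldehyde, 1,2-aryl shift with loss of N2 (Roskamp-type homologation with aryl migration), closure of a phenol onto the new formyl ester and dehydration; this is the established one-pot route from salicylaldehydes to benzofuran-3-carboxylates. The two hydroxyls of 2 are equivalent, so a single benzofuran should form and the spectator OH becomes O4–H.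

Step 3
Reactants: 5 ethyl 4-hydroxy-6-methoxybenzofuran-3-carboxylate
Product: 6 ethyl 4-hydroxy-5-iodo-6-methoxybenzofuran-3-carboxylate
Conditions: BnMe3N·ICl2 (1.05 equiv), CaCO3, CH2Cl2/MeOH, rt
Reagents that add atoms: benzyltrimethylammonium dichloroiodate, C[N+](C)(C)Cc1ccccc1.Cl[I-]Cl
Why: Electrophilic aromatic iodination ortho to a free, carbonyl-chelated phenol; the same reagent iodinates 5-hydroxy-7-methoxyflavones between OH and OMe, the position that corresponds to C5 here. C2 is deactivated by the ester.

Step 4
Reactants: 6 ethyl 4-hydroxy-5-iodo-6-methoxybenzofuran-3-carboxylate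
Product: 7 ethyl 4-(benzyloxy)-5-iodo-6-methoxybenzofuran-3-carboxylate
Conditions: BnBr, K2CO3, DMF, 50 °C
Reagents that add atoms: benzyl bromide, BrCc1ccccc1
Why: Williamson benzylation of the only hydroxyl; the ortho iodine raises its acidity, and warm DMF overcomes the crowding between the iodine and the peri ester.

Step 5
Reactants: 7 ethyl 4-(benzyloxy)-5-iodo-6-methoxybenzofuran-3-carboxylate; 8 2-methylbut-3-en-2-ol
Product: 10 ethyl 4-(benzyloxy)-5-(3-hydroxy-3-methylbutyl)-6-methoxybenzofuran-3-carboxylate, via alkylborane 9 (not isolated)
Conditions: 8, 9-BBN-H (2.2 equiv), THF, 0 °C to rt; then 7, PdCl2(dppf) (5 mol%), aq K3PO4, DMF, 60 °C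
Reagents that add atoms: 9-borabicyclo[3.3.1]nonane (9-BBN-H), B1C2CCCC1CCC2 (boron carrier for 9 only; none of its atoms stays in 10)
Why: Anti-Markovnikov hydroboration puts boron on the terminal carbon, and B-alkyl Suzuki–Miyaura coupling with the aryl iodide then forms C5–CH2. No hydrogenation is involved, so the benzyl ether is safe, and the tertiary hydroxyl reacts only slowly with the borane.

Step 6
Reactants: 10 ethyl 4-(benzyloxy)-5-(3-hydroxy-3-methylbutyl)-6-methoxybenzofuran-3-carboxylate
Product: 11 4-(benzyloxy)-5-(3-hydroxy-3-methylbutyl)-6-methoxybenzofuran-3-carboxylic acid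
Conditions: LiOH, THF/MeOH/H2O, 50 °C; then 1 M HCl to pH 4, 0 °C
Reagents that add atoms: lithium hydroxide, [Li+].[OH-]
Why: Ester saponification by acyl–oxygen cleavage; brief cold acidification to pH 4 is too mild to ionise the tertiary alcohol, and O4 is benzylated so no chroman can form.

Step 7
Reactants: 12 4-bromoresorcinol
Product: 13 5-(benzyloxy)-2-bromophenol
Conditions: BnBr (1.0 equiv), K2CO3 (1.0 equiv), acetone, reflux
Reagents that add atoms: benzyl bromide, BrCc1ccccc1
Why: Williamson mono-benzylation at the hydroxyl para to bromine, which is less hindered and gives the more nucleophilic phenoxide; the ortho-bromo hydroxyl is shielded and is the one needed free for the ester.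

Step 8
Reactants: 11 4-(benzyloxy)-5-(3-hydroxy-3-methylbutyl)-6-methoxybenzofuran-3-carboxylic acid; 13 5-(benzyloxy)-2-bromophenol
Product: 14 5-(benzyloxy)-2-bromophenyl 4-(benzyloxy)-5-(3-hydroxy-3-methylbutyl)-6-methoxybenzofuran-3-carboxylate
Conditions: EDC·HCl, DMAP, CH2Cl2, 0 °C to rt
Reagents that add atoms: none
Why: Steglich esterification through the acylpyridinium ion; the phenol is acylated fast while the tertiary alcohol is far too hindered to compete, and no acid chloride or free acid is generated.

Step 9
Reactants: 14 5-(benzyloxy)-2-bromophenyl 4-(benzyloxy)-5-(3-hydroxy-3-methylbutyl)-6-methoxybenzofuran-3-carboxylate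
Product: 15 3,7-bis(benzyloxy)-8-(3-hydroxy-3-methylbutyl)-9-methoxy-6H-benzofuro[3,2-c]chromen-6-one
Conditions: Pd(OAc)2 (10 mol%), PCy3·HBF4 (20 mol%), K2CO3 (2.0 equiv), DMA, 120 °C
Reagents that add atoms: none
Why: Pd(OAc)2 is reduced in the flask to zerovalent palladium bearing PCy3, which inserts into the C1'–Br bond, the only carbon–halogen bond of 14. After bromide is exchanged for carbonate or acetate and the ester rotates so that the O-aryl group lies syn to C2, the furan C2–H is cleaved by concerted metalation–deprotonation; it is the most acidic C–H present, alpha to O1 and beta to the ester carbonyl. The seven-membered diaryl palladacycle then undergoes reductive elimination, which forms C2–C1' and closes the six-membered lactone ring by sp2–sp2 bond formation within the ester tether. The closest known reaction type is the palladium-catalysed intramolecular direct arylation of 2-halophenyl arene- and heteroarenecarboxylates to benzocoumarins and coumestans. No stereocentre is formed. Site selectivity is secured by the tether, because no other C–H can share a palladacycle of seven or fewer members with C1'. Chemoselectivity for C–Br over the ester C–O bond follows from the much faster insertion of the electron-rich phosphine complex into aryl bromides, and dry carbonate limits acyl cleavage.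

Step 10
Reactants: 15 3,7-bis(benzyloxy)-8-(3-hydroxy-3-methylbutyl)-9-methoxy-6H-benzofuro[3,2-c]chromen-6-one
Product: 16 5-(benzyloxy)-2-[4-(benzyloxy)-3-(hydroxymethyl)-5-(3-hydroxy-3-methylbutyl)-6-methoxybenzofuran-2-yl]phenol
Conditions: LiAlH4 (2.5 equiv), THF, 0 °C; H2O/aq NaOH work-up
Reagents that add atoms: none
Why: Hydride reduction of the aryl lactone to the primary alcohol and the phenoxide; low temperature and a non-acidic work-up avoid over-reduction and acid-induced dehydrative re-closure of the diol to a cyclic ether.

Step 11
Reactants: 16 5-(benzyloxy)-2-[4-(benzyloxy)-3-(hydroxymethyl)-5-(3-hydroxy-3-methylbutyl)-6-methoxybenzofuran-2-yl]phenol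
Product: 17 4-[4-(benzyloxy)-2-[4-(benzyloxy)-2-methoxyphenyl]-3-(hydroxymethyl)-6-methoxybenzofuran-5-yl]-2-methylbutan-2-ol
Conditions: MeI, K2CO3, acetone, rt to 40 °C
Reagents that add atoms: iodomethane, CI
Why: Williamson methylation of the only phenol; carbonate does not deprotonate the primary or tertiary alcohol, and O4 and O4' are benzylated, so only O2' is alkylated.

Step 12
Reactants: 17 4-[4-(benzyloxy)-2-[4-(benzyloxy)-2-methoxyphenyl]-3-(hydroxymethyl)-6-methoxybenzofuran-5-yl]-2-methylbutan-2-ol
Product: 18 4-(benzyloxy)-2-[4-(benzyloxy)-2-methoxyphenyl]-5-(3-hydroxy-3-methylbutyl)-6-methoxybenzofuran-3-carbaldehyde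
Conditions: MnO2 (excess), CH2Cl2, rt
Reagents that add atoms: none
Why: MnO2 oxidation of an activated heterobenzylic alcohol to the aldehyde; the tertiary alcohol cannot be oxidised and the neutral medium spares it.

Step 13
Reactants: 18 4-(benzyloxy)-2-[4-(benzyloxy)-2-methoxyphenyl]-5-(3-hydroxy-3-methylbutyl)-6-methoxybenzofuran-3-carbaldehyde
Product: 19 4-hydroxy-2-(4-hydroxy-2-methoxyphenyl)-5-(3-hydroxy-3-methylbutyl)-6-methoxybenzofuran-3-carbaldehyde
Conditions: H2 (1 atm), 10% Pd/C, EtOAc, rt, stopped at full debenzylation
Reagents that add atoms: none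
Why: Hydrogenolysis of two aryl benzyl ethers under neutral conditions; the aldehyde is conjugated with O1 and the donor aryl ring (a vinylogous formate), so it should be reduced more slowly than the ethers are cleaved in a non-protic solvent. No acid is present to close the tertiary alcohol onto the freed O4–H.

## Compound list

1 | 2,4,6-trihydroxybenzaldehyde | O=Cc1c(O)cc(O)cc1O | starting material
2 | 2,6-dihydroxy-4-methoxybenzaldehyde | COc1cc(O)c(C=O)c(O)c1 | intermediate
3 | ethyl diazoacetate | CCOC(=O)C=[N+]=[N-] | starting material
4 | ethyl 2,4-dihydroxy-6-methoxy-2,3-dihydrobenzofuran-3-carboxylate (cyclic hemiacetal, racemic diastereomer mixture, not isolated) | CCOC(=O)C1C(O)Oc2cc(OC)cc(O)c21 | intermediate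
5 | ethyl 4-hydroxy-6-methoxybenzofuran-3-carboxylate | CCOC(=O)c1coc2cc(OC)cc(O)c12 | intermediate
6 | ethyl 4-hydroxy-5-iodo-6-methoxybenzofuran-3-carboxylate | CCOC(=O)c1coc2cc(OC)c(I)c(O)c12 | intermediate
7 | ethyl 4-(benzyloxy)-5-iodo-6-methoxybenzofuran-3-carboxylate | CCOC(=O)c1coc2cc(OC)c(I)c(OCc3ccccc3)c12 | intermediate
8 | 2-methylbut-3-en-2-ol | C=CC(C)(C)O | starting material
9 | 9-(3-hydroxy-3-methylbutyl)-9-borabicyclo[3.3.1]nonane (not isolated) | CC(C)(O)CCB1C2CCCC1CCC2 | intermediate
10 | ethyl 4-(benzyloxy)-5-(3-hydroxy-3-methylbutyl)-6-methoxybenzofuran-3-carboxylate | CCOC(=O)c1coc2cc(OC)c(CCC(C)(C)O)c(OCc3ccccc3)c12 | intermediate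
11 | 4-(benzyloxy)-5-(3-hydroxy-3-methylbutyl)-6-methoxybenzofuran-3-carboxylic acid | O=C(O)c1coc2cc(OC)c(CCC(C)(C)O)c(OCc3ccccc3)c12 | intermediate
12 | 4-bromoresorcinol (4-bromobenzene-1,3-diol) | Oc1ccc(Br)c(O)c1 | starting material
13 | 5-(benzyloxy)-2-bromophenol | Oc1cc(OCc2ccccc2)ccc1Br | intermediate
14 | 5-(benzyloxy)-2-bromophenyl 4-(benzyloxy)-5-(3-hydroxy-3-methylbutyl)-6-methoxybenzofuran-3-carboxylate | O=C(Oc1cc(OCc2ccccc2)ccc1Br)c1coc2cc(OC)c(CCC(C)(C)O)c(OCc3ccccc3)c12 | intermediate
15 | 3,7-bis(benzyloxy)-8-(3-hydroxy-3-methylbutyl)-9-methoxy-6H-benzofuro[3,2-c]chromen-6-one (coumestan lactone) | O=C1Oc2cc(OCc3ccccc3)ccc2-c2oc3cc(OC)c(CCC(C)(C)O)c(OCc4ccccc4)c3c12 | intermediate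
16 | 5-(benzyloxy)-2-[4-(benzyloxy)-3-(hydroxymethyl)-5-(3-hydroxy-3-methylbutyl)-6-methoxybenzofuran-2-yl]phenol | OCc1c(-c2ccc(OCc3ccccc3)cc2O)oc2cc(OC)c(CCC(C)(C)O)c(OCc3ccccc3)c12 | intermediate
17 | 4-[4-(benzyloxy)-2-[4-(benzyloxy)-2-methoxyphenyl]-3-(hydroxymethyl)-6-methoxybenzofuran-5-yl]-2-methylbutan-2-ol | OCc1c(-c2ccc(OCc3ccccc3)cc2OC)oc2cc(OC)c(CCC(C)(C)O)c(OCc3ccccc3)c12 | intermediate
18 | 4-(benzyloxy)-2-[4-(benzyloxy)-2-methoxyphenyl]-5-(3-hydroxy-3-methylbutyl)-6-methoxybenzofuran-3-carbaldehyde | O=Cc1c(-c2ccc(OCc3ccccc3)cc2OC)oc2cc(OC)c(CCC(C)(C)O)c(OCc3ccccc3)c12 | intermediate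
19 | 4-hydroxy-2-(4-hydroxy-2-methoxyphenyl)-5-(3-hydroxy-3-methylbutyl)-6-methoxybenzofuran-3-carbaldehyde | COc1cc(O)ccc1-c1oc2cc(OC)c(CCC(C)(C)O)c(O)c2c1C=O | target

## Step count and least certain steps

Total: 13 steps. Longest linear sequence: 12 steps (steps 1 to 6 and 8 to 13); step 7 is the one-step side branch.

**Step 9 (key step).** The most likely failure is loss of the tether before the C–H bond is reached. The reactive ester rotamer, with the O-aryl group syn to C2, is the minor one. Acyl cleavage of the activated aryl ester by carbonate or traces of water, or hydrodebromination of the arylpalladium species, can therefore outrun palladation. The fallback gives up the tether and sets out from 13 and 10. Methylation of 13 (MeI, K2CO3) gives 4-(benzyloxy)-1-bromo-2-methoxybenzene F1. Intermolecular palladium-catalysed direct C2-arylation of ester 10 with this bromide (Pd(OAc)2, PCy3·HBF4, PivOH, K2CO3, DMA, 110 °C) gives ethyl 4-(benzyloxy)-2-[4-(benzyloxy)-2-methoxyphenyl]-5-(3-hydroxy-3-methylbutyl)-6-methoxybenzofuran-3-carboxylate F2. Reduction with LiAlH4 returns to the route at 17. Site selectivity then rests on the acidity of C2–H alone.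

**Step 2.** Addition of the diazo ester to the doubly hydrogen-bonded, strongly donor-substituted aldehyde may be slow, so that acid-promoted consumption of the diazo ester or alkylation of the electron-rich ring takes over. The fallback sets out from 2 and removes the second free hydroxyl first. Mono-benzylation (BnBr 1 equiv, K2CO3; the remaining OH is held by the carbonyl) gives 2-(benzyloxy)-6-hydroxy-4-methoxybenzaldehyde F3, an ordinary alkoxysalicylaldehyde. Annulation with 3 under the conditions of step 2 gives ethyl 4-(benzyloxy)-6-methoxybenzofuran-3-carboxylate F4. Hydrogenolysis (H2, Pd/C) returns to the route at 5.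

**Step 3.** Iodination may occur at C7 (para to the hydroxyl) or twice, because C5 and C7 are both doubly activated. The fallback sets out from 5 and places the chain at C5 by sigmatropic transfer from O4:
- Copper-catalysed O-alkylation with 3-chloro-3-methylbut-1-yne (DBU, CuCl2 cat., MeCN) gives ethyl 6-methoxy-4-[(2-methylbut-3-yn-2-yl)oxy]benzofuran-3-carboxylate F5.
- Semihydrogenation (H2, Pd/CaCO3 poisoned with Pb(OAc)2, quinoline) gives ethyl 6-methoxy-4-[(2-methylbut-3-en-2-yl)oxy]benzofuran-3-carboxylate F6.
- Aromatic Claisen rearrangement on heating in toluene can only reach C5 and gives ethyl 4-hydroxy-6-methoxy-5-(3-methylbut-2-en-1-yl)benzofuran-3-carboxylate F7.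
- Benzylation gives ethyl 4-(benzyloxy)-6-methoxy-5-(3-methylbut-2-en-1-yl)benzofuran-3-carboxylate F8.
- Mukaiyama hydration (Co(acac)2, PhSiH3, O2) of the trisubstituted alkene returns to the route at 10.

**Step 5.** Oxidative addition and transmetalation at the doubly ortho-substituted, electron-rich iodide may be slow, so that protodeiodination or beta-hydride elimination of the alkylpalladium species competes; the free hydroxyl may also tie up borane. The fallback sets out from 7. Sonogashira coupling with 2-methylbut-3-yn-2-ol (Pd(PPh3)2Cl2, CuI, Et3N, 60 °C), which is less sensitive to crowding, gives ethyl 4-(benzyloxy)-5-(3-hydroxy-3-methylbut-1-yn-1-yl)-6-methoxybenzofuran-3-carboxylate F9. Hydrogenation of the triple bond over PtO2 (H2, EtOAc), which leaves aryl benzyl ethers intact, returns to the route at 10.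

**Step 13.** Over-reduction of the formyl group to hydroxymethyl or methyl may accompany debenzylation. The fallback sets out from 17 and reverses the order of the last two operations. Hydrogenolysis of 17 (H2, Pd/C, EtOAc) gives 2-(4-hydroxy-2-methoxyphenyl)-3-(hydroxymethyl)-5-(3-hydroxy-3-methylbutyl)-6-methoxybenzofuran-4-ol F10. MnO2 then oxidises only the activated heterobenzylic alcohol, as it does with hydroxybenzyl alcohols, and arrives at 19.

## Further compounds

F1 | step 9 | 4-(benzyloxy)-1-bromo-2-methoxybenzene | COc1cc(OCc2ccccc2)ccc1Br
F2 | step 9 | ethyl 4-(benzyloxy)-2-[4-(benzyloxy)-2-methoxyphenyl]-5-(3-hydroxy-3-methylbutyl)-6-methoxybenzofuran-3-carboxylate | CCOC(=O)c1c(-c2ccc(OCc3ccccc3)cc2OC)oc2cc(OC)c(CCC(C)(C)O)c(OCc3ccccc3)c12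
F3 | step 2 | 2-(benzyloxy)-6-hydroxy-4-methoxybenzaldehyde | COc1cc(O)c(C=O)c(OCc2ccccc2)c1
F4 | step 2 | ethyl 4-(benzyloxy)-6-methoxybenzofuran-3-carboxylate | CCOC(=O)c1coc2cc(OC)cc(OCc3ccccc3)c12
F5 | step 3 | ethyl 6-methoxy-4-[(2-methylbut-3-yn-2-yl)oxy]benzofuran-3-carboxylate | CCOC(=O)c1coc2cc(OC)cc(OC(C)(C)C#C)c12
F6 | step 3 | ethyl 6-methoxy-4-[(2-methylbut-3-en-2-yl)oxy]benzofuran-3-carboxylate | CCOC(=O)c1coc2cc(OC)cc(OC(C)(C)C=C)c12
F7 | step 3 | ethyl 4-hydroxy-6-methoxy-5-(3-methylbut-2-en-1-yl)benzofuran-3-carboxylate | CCOC(=O)c1coc2cc(OC)c(CC=C(C)C)c(O)c12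
F8 | step 3 | ethyl 4-(benzyloxy)-6-methoxy-5-(3-methylbut-2-en-1-yl)benzofuran-3-carboxylate | CCOC(=O)c1coc2cc(OC)c(CC=C(C)C)c(OCc3ccccc3)c12
F9 | step 5 | ethyl 4-(benzyloxy)-5-(3-hydroxy-3-methylbut-1-yn-1-yl)-6-methoxybenzofuran-3-carboxylate | CCOC(=O)c1coc2cc(OC)c(C#CC(C)(C)O)c(OCc3ccccc3)c12
F10 | step 13 | 2-(4-hydroxy-2-methoxyphenyl)-3-(hydroxymethyl)-5-(3-hydroxy-3-methylbutyl)-6-methoxybenzofuran-4-ol | OCc1c(-c2ccc(O)cc2OC)oc2cc(OC)c(CCC(C)(C)O)c(O)c12
A1 | alternative 1 | methyl 2-diazo-2-[4-methoxy-6-[[2-methoxy-4-(triisopropylsilyloxy)benzyl]oxy]-3-[3-methyl-3-(triethylsilyloxy)butyl]-2-(pivaloyloxy)phenyl]acetate | COC(=O)C(=[N+]=[N-])c1c(OCc2ccc(O[Si](C(C)C)(C(C)C)C(C)C)cc2OC)cc(OC)c(CCC(C)(C)O[Si](CC)(CC)CC)c1OC(=O)C(C)(C)C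
A2 | alternative 1 | methyl 6-methoxy-2-[2-methoxy-4-(triisopropylsilyloxy)phenyl]-5-[3-methyl-3-(triethylsilyloxy)butyl]-4-(pivaloyloxy)-2,3-dihydrobenzofuran-3-carboxylate (racemic, cis and trans) | COC(=O)C1C(c2ccc(O[Si](C(C)C)(C(C)C)C(C)C)cc2OC)Oc2cc(OC)c(CCC(C)(C)O[Si](CC)(CC)CC)c(OC(=O)C(C)(C)C)c21
A3 | alternative 2 | 4-(benzyloxy)-3'-[4-(benzyloxy)-2-methoxyphenyl]-5-(3-hydroxy-3-methylbutyl)-6-methoxy-2H-spiro[benzofuran-3,2'-oxiran]-2-one (racemic) | O=C1Oc2cc(OC)c(CCC(C)(C)O)c(OCc3ccccc3)c2C13OC3c1ccc(OCc3ccccc3)cc1OC
A4 | alternative 2 | methyl 4-(benzyloxy)-2-[4-(benzyloxy)-2-methoxyphenyl]-5-(3-hydroxy-3-methylbutyl)-6-methoxybenzofuran-3-carboxylate | COC(=O)c1c(-c2ccc(OCc3ccccc3)cc2OC)oc2cc(OC)c(CCC(C)(C)O)c(OCc3ccccc3)c12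
A5 | alternative 3 | 1-[5-[4-(benzyloxy)-2-methoxyphenyl]-4-(1,3-dioxolan-2-yl)furan-2-yl]-2-diazoethan-1-one | [N-]=[N+]=CC(=O)c1cc(C2OCCO2)c(-c2ccc(OCc3ccccc3)cc2OC)o1
A6 | alternative 3 | triethyl[(6-methoxy-2-methylhex-5-yn-2-yl)oxy]silane | COC#CCCC(C)(C)O[Si](CC)(CC)CC
A7 | alternative 3 | 2-[4-(benzyloxy)-2-methoxyphenyl]-3-(1,3-dioxolan-2-yl)-6-methoxy-5-[3-methyl-3-(triethylsilyloxy)butyl]benzofuran-4-ol | COc1cc(OCc2ccccc2)ccc1-c1oc2cc(OC)c(CCC(C)(C)O[Si](CC)(CC)CC)c(O)c2c1C1OCCO1
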